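**Retrosynthetic overview**

- The target is a trans-(2S,3S)-2,3-diaryl-2,3-dihydrobenzofuran. It comes from one hydrogenation that saturates a stilbene C=C and removes five O-benzyl groups; the stilbene comes from a Mizoroki–Heck coupling of a 6-bromo-dihydrobenzofuran with 4-benzyloxystyrene.
- The trans core comes from acid equilibration at C2 of the cis isomer (C3 untouched); the same acid removes the unused second benzylic ether arm.
- The cis-dihydrobenzofuran comes from an enantioselective dirhodium-carbene C–H insertion of a diaryldiazomethane into an O–CH2–aryl bond (forms C2–C3). Two identical ortho arms remove any regiochemical choice.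
- The diazo compound comes from a hydrazone, made by imine–hydrazone exchange on the N–H ketimine from an aryl Grignard and a 4-bromo-2,6-bis(arylmethoxy)benzonitrile; the nitrile comes from a double SNAr on 4-bromo-2,6-difluorobenzonitrile.
- Ring order: all benzene rings are bought; the dihydrofuran ring is the only ring formed (step 4).

Rh2(PTAD)4, dirhodium tetrakis[(1-adamantyl)(phthalimido)acetate], is used as the catalyst antipode that gives the (3S) centre; the sense is checked on the first run.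

**Route**

Step 1
Reactants: 1 2,4-bis(benzyloxy)benzaldehyde
Product: 2 [2,4-bis(benzyloxy)phenyl]methanol
Conditions: NaBH4 (1.0 equiv), MeOH/THF 1:1, 0 °C to rt
Reagents that add atoms: none
Why: Borohydride reduction (hydride addition to the aldehyde) is selective for C=O and leaves the benzyl ethers untouched; no stereocentre is formed.

Step 2
Reactants: 2 [2,4-bis(benzyloxy)phenyl]methanol (2.2 equiv); 3 4-bromo-2,6-difluorobenzonitrile
Product: 6 4-bromo-2,6-bis{[2,4-bis(benzyloxy)phenyl]methoxy}benzonitrile, via sodium alkoxide 4 (not isolated), via monoether fluoronitrile 5 (not isolated)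
Conditions: NaH (2.4 equiv), THF/DMF 4:1, 0 °C; then 3, 0 °C to 45 °C
Reagents that add atoms: none
Why: Twofold nucleophilic aromatic substitution (SNAr): both fluorides are ortho to the nitrile and leave far faster than the para bromide, and the nitrile keeps the ring activated for the second displacement; no stereocentre.

Step 3
Reactants: 6 4-bromo-2,6-bis{[2,4-bis(benzyloxy)phenyl]methoxy}benzonitrile; 7 1-bromo-3,5-bis(benzyloxy)benzene (1.5 equiv)
Product: 11 {(4-bromo-2,6-bis{[2,4-bis(benzyloxy)phenyl]methoxy}phenyl)[3,5-bis(benzyloxy)phenyl]methylidene}hydrazine (N-unsubstituted hydrazone), via arylmagnesium bromide 8 (not isolated), via bromomagnesium ketimide 9 (not isolated), via free ketimine 10 (not isolated)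
Conditions: 7, Mg turnings, THF, 45 °C; add 6 in toluene, 70 °C; cool, MeOH; then N2H4·H2O (15 equiv), AcOH (2 equiv), EtOH, 75 °C
Reagents that add atoms: hydrazine (used as the monohydrate), NN
Why: Grignard addition to a nitrile stops at the ketimide (the linear nitrile tolerates two ortho ethers and ArMgBr does not exchange with the aryl bromide), and the N–H ketimine then undergoes imine–hydrazone exchange (transimination), which is easier than condensing hydrazine with the corresponding 2,6-disubstituted ketone; no stereocentre.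

Step 4
Reactants: 11 the hydrazone
Product: 13 (2R,3S)-6-bromo-2-[2,4-bis(benzyloxy)phenyl]-3-[3,5-bis(benzyloxy)phenyl]-4-{[2,4-bis(benzyloxy)phenyl]methoxy}-2,3-dihydro-1-benzofuran (2,3-cis), via diaryldiazomethane 12 (not isolated)
Conditions: MnO2 (activated, 8 equiv), CH2Cl2, 0 °C, filter through diatomaceous earth; then add to Rh2(PTAD)4 (1 mol%, antipode giving 3S), CH2Cl2, 0 °C
Reagents that add atoms: none
Why: MnO2 dehydrogenates the hydrazone to the diaryldiazomethane, whose donor/donor dirhodium carbene (divalent rhodium, chiral carboxylate ligands) undergoes intramolecular 1,5 C–H insertion into a benzylic ether C–H bond; the two arms are equivalent, the chiral catalyst fixes C3 as S and the kinetic ring closure places the C2 aryl cis to it (2R).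

Step 5
Reactants: 13 the cis-dihydrobenzofuran
Product: 15 (2S,3S)-6-bromo-2-[2,4-bis(benzyloxy)phenyl]-3-[3,5-bis(benzyloxy)phenyl]-2,3-dihydro-1-benzofuran-4-ol (2,3-trans), via trans diether 14 (not isolated)
Conditions: CF3CO2H (10 vol%), 1,3,5-trimethoxybenzene (5 equiv), CH2Cl2, 0 °C to rt
Reagents that add atoms: none
Why: Acid ionises the benzylic, ortho/para-dialkoxy-stabilised C2–O bond and the phenol oxygen recloses to the thermodynamically preferred trans isomer (epimerisation at C2 only, C3 stays S), while the same acid cleaves the 2,4-dialkoxybenzyl aryl ether and the arene scavenger takes up the benzyl cation by Friedel–Crafts alkylation.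

Step 6
Reactants: 15 the trans bromophenol; 16 1-(benzyloxy)-4-ethenylbenzene (4-benzyloxystyrene, 1.5 equiv)
Product: 17 (2S,3S)-2-[2,4-bis(benzyloxy)phenyl]-3-[3,5-bis(benzyloxy)phenyl]-6-{(E)-2-[4-(benzyloxy)phenyl]ethenyl}-2,3-dihydro-1-benzofuran-4-ol
Conditions: Pd(OAc)2 (5 mol%), P(o-tol)3 (12 mol%), Et3N (3 equiv), DMF, 100 °C
Reagents that add atoms: none
Why: Mizoroki–Heck reaction: oxidative addition of the unhindered aryl bromide to zerovalent palladium, syn insertion of the styrene and syn β-hydride elimination give the E-stilbene; the acid-free conditions leave both stereocentres and the free phenol alone.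

Step 7
Reactants: 17 the pentabenzyl stilbene
Product: 19 4-[(2S,3S)-3-(3,5-dihydroxyphenyl)-4-hydroxy-6-[2-(4-hydroxyphenyl)ethyl]-2,3-dihydro-1-benzofuran-2-yl]benzene-1,3-diol (target), via pentabenzyl bibenzyl 18 (not isolated)
Conditions: H2 (1 atm), Pd/C (10 wt% Pd), EtOAc/EtOH 1:1, rt, stopped at six equivalents of H2
Reagents that add atoms: none
Why: Heterogeneous catalytic hydrogenation saturates the stilbene first and then hydrogenolyses the five primary O-benzyl ethers; the ring C2–O bond is a secondary, internal benzylic ether that cleaves more slowly, so both stereocentres are retained.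

**Compound list**

1 | 2,4-bis(benzyloxy)benzaldehyde | O=Cc1ccc(OCc2ccccc2)cc1OCc1ccccc1 | starting material
2 | [2,4-bis(benzyloxy)phenyl]methanol | OCc1ccc(OCc2ccccc2)cc1OCc1ccccc1 | intermediate
3 | 4-bromo-2,6-difluorobenzonitrile | N#Cc1c(F)cc(Br)cc1F | starting material
4 | sodium [2,4-bis(benzyloxy)phenyl]methanolate | [Na+].[O-]Cc1ccc(OCc2ccccc2)cc1OCc1ccccc1 | intermediate, not isolated
5 | 4-bromo-2-{[2,4-bis(benzyloxy)phenyl]methoxy}-6-fluorobenzonitrile | N#Cc1c(F)cc(Br)cc1OCc1ccc(OCc2ccccc2)cc1OCc1ccccc1 | intermediate, not isolated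
6 | 4-bromo-2,6-bis{[2,4-bis(benzyloxy)phenyl]methoxy}benzonitrile | N#Cc1c(OCc2ccc(OCc3ccccc3)cc2OCc2ccccc2)cc(Br)cc1OCc1ccc(OCc2ccccc2)cc1OCc1ccccc1 | intermediate
7 | 1-bromo-3,5-bis(benzyloxy)benzene | Brc1cc(OCc2ccccc2)cc(OCc2ccccc2)c1 | starting material
8 | [3,5-bis(benzyloxy)phenyl]magnesium bromide | Br[Mg]c1cc(OCc2ccccc2)cc(OCc2ccccc2)c1 | intermediate, not isolated
9 | N-bromomagnesium salt of ketimine 10 | Br[Mg]N=C(c1cc(OCc2ccccc2)cc(OCc2ccccc2)c1)c1c(OCc2ccc(OCc3ccccc3)cc2OCc2ccccc2)cc(Br)cc1OCc1ccc(OCc2ccccc2)cc1OCc1ccccc1 | intermediate, not isolated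
10 | 1-(4-bromo-2,6-bis{[2,4-bis(benzyloxy)phenyl]methoxy}phenyl)-1-[3,5-bis(benzyloxy)phenyl]methanimine | N=C(c1cc(OCc2ccccc2)cc(OCc2ccccc2)c1)c1c(OCc2ccc(OCc3ccccc3)cc2OCc2ccccc2)cc(Br)cc1OCc1ccc(OCc2ccccc2)cc1OCc1ccccc1 | intermediate, not isolated
11 | {(4-bromo-2,6-bis{[2,4-bis(benzyloxy)phenyl]methoxy}phenyl)[3,5-bis(benzyloxy)phenyl]methylidene}hydrazine | NN=C(c1cc(OCc2ccccc2)cc(OCc2ccccc2)c1)c1c(OCc2ccc(OCc3ccccc3)cc2OCc2ccccc2)cc(Br)cc1OCc1ccc(OCc2ccccc2)cc1OCc1ccccc1 | intermediate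
12 | 5-bromo-1,3-bis{[2,4-bis(benzyloxy)phenyl]methoxy}-2-{[3,5-bis(benzyloxy)phenyl](diazo)methyl}benzene | [N-]=[N+]=C(c1cc(OCc2ccccc2)cc(OCc2ccccc2)c1)c1c(OCc2ccc(OCc3ccccc3)cc2OCc2ccccc2)cc(Br)cc1OCc1ccc(OCc2ccccc2)cc1OCc1ccccc1 | intermediate, not isolated
13 | (2R,3S)-6-bromo-2-[2,4-bis(benzyloxy)phenyl]-3-[3,5-bis(benzyloxy)phenyl]-4-{[2,4-bis(benzyloxy)phenyl]methoxy}-2,3-dihydro-1-benzofuran (cis) | Brc1cc(OCc2ccc(OCc3ccccc3)cc2OCc2ccccc2)c2c(c1)O[C@@H](c1ccc(OCc3ccccc3)cc1OCc1ccccc1)[C@H]2c1cc(OCc2ccccc2)cc(OCc2ccccc2)c1 | intermediate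
14 | (2S,3S)-6-bromo-2-[2,4-bis(benzyloxy)phenyl]-3-[3,5-bis(benzyloxy)phenyl]-4-{[2,4-bis(benzyloxy)phenyl]methoxy}-2,3-dihydro-1-benzofuran (trans) | Brc1cc(OCc2ccc(OCc3ccccc3)cc2OCc2ccccc2)c2c(c1)O[C@H](c1ccc(OCc3ccccc3)cc1OCc1ccccc1)[C@H]2c1cc(OCc2ccccc2)cc(OCc2ccccc2)c1 | intermediate, not isolated
15 | (2S,3S)-6-bromo-2-[2,4-bis(benzyloxy)phenyl]-3-[3,5-bis(benzyloxy)phenyl]-2,3-dihydro-1-benzofuran-4-ol (trans) | Brc1cc(O)c2c(c1)O[C@H](c1ccc(OCc3ccccc3)cc1OCc1ccccc1)[C@H]2c1cc(OCc2ccccc2)cc(OCc2ccccc2)c1 | intermediate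
16 | 1-(benzyloxy)-4-ethenylbenzene | C=Cc1ccc(OCc2ccccc2)cc1 | starting material
17 | (2S,3S)-2-[2,4-bis(benzyloxy)phenyl]-3-[3,5-bis(benzyloxy)phenyl]-6-{(E)-2-[4-(benzyloxy)phenyl]ethenyl}-2,3-dihydro-1-benzofuran-4-ol | c1ccccc1COc1ccc(/C=C/c2cc(O)c3c(c2)O[C@H](c2ccc(OCc4ccccc4)cc2OCc2ccccc2)[C@H]3c2cc(OCc3ccccc3)cc(OCc3ccccc3)c2)cc1 | intermediate
18 | (2S,3S)-2-[2,4-bis(benzyloxy)phenyl]-3-[3,5-bis(benzyloxy)phenyl]-6-{2-[4-(benzyloxy)phenyl]ethyl}-2,3-dihydro-1-benzofuran-4-ol | c1ccccc1COc1ccc(CCc2cc(O)c3c(c2)O[C@H](c2ccc(OCc4ccccc4)cc2OCc2ccccc2)[C@H]3c2cc(OCc3ccccc3)cc(OCc3ccccc3)c2)cc1 | intermediate, not isolated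
19 | 4-[(2S,3S)-3-(3,5-dihydroxyphenyl)-4-hydroxy-6-[2-(4-hydroxyphenyl)ethyl]-2,3-dihydro-1-benzofuran-2-yl]benzene-1,3-diol | Oc1ccc(CCc2cc(O)c3c(c2)O[C@H](c2ccc(O)cc2O)[C@H]3c2cc(O)cc(O)c2)cc1 | target

**Totals**

Total step count: 7. Longest linear sequence: 7 steps (1 to 19).

**Three steps most likely to fail**

Step 4 (carbene C–H insertion). The carbene carbon carries a 2,6-disubstituted aryl ring, which is more crowded than the usual substrates for this reaction, so yield or enantioselectivity may drop. The fallback gives up catalyst control and resolves instead. It sets out from 11 and comes back at 13. Oxidation with MnO2 to 12 and decomposition with dirhodium tetraacetate Rh2(OAc)4 in CH2Cl2 gives the racemic cis product, that is 13 together with its antipode (2S,3R)-6-bromo-2-[2,4-bis(benzyloxy)phenyl]-3-[3,5-bis(benzyloxy)phenyl]-4-{[2,4-bis(benzyloxy)phenyl]methoxy}-2,3-dihydro-1-benzofuran F5. Preparative supercritical-fluid chromatography on an amylose tris(3,5-dimethylphenylcarbamate) stationary phase then delivers 13.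

Step 5 (acid epimerisation with loss of the spare ether). The released benzyl cation may alkylate ring A of the product, and loss of H3 from the open cation (E1) would erode the enantiomeric purity. The fallback moves the epimerisation to the very end and sets out from 13, coming back at 19. Heck coupling of 13 with 16 under the step 6 conditions gives (2R,3S)-2-[2,4-bis(benzyloxy)phenyl]-3-[3,5-bis(benzyloxy)phenyl]-6-{(E)-2-[4-(benzyloxy)phenyl]ethenyl}-4-{[2,4-bis(benzyloxy)phenyl]methoxy}-2,3-dihydro-1-benzofuran F6. Hydrogenation over Pd/C as in step 7 then reduces the alkene and removes every benzylic ether, the spare arm included, to give the cis hexaphenol 4-[(2R,3S)-3-(3,5-dihydroxyphenyl)-4-hydroxy-6-[2-(4-hydroxyphenyl)ethyl]-2,3-dihydro-1-benzofuran-2-yl]benzene-1,3-diol F7. Brief treatment with CF3CO2H (1 vol%) in MeCN at 0 °C to rt equilibrates C2 through the hydroxy-stabilised benzylic cation to the trans isomer 19.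

Step 3 (Grignard addition to the hindered nitrile and imine–hydrazone exchange). Either the addition or the exchange may stall. The fallback builds the ketone and introduces nitrogen with a silyl hydrazine; it sets out from 6 and comes back at 11.
- Reduction of 6 with i-Bu2AlH (toluene, −78 °C, then aqueous potassium sodium tartrate) gives 4-bromo-2,6-bis{[2,4-bis(benzyloxy)phenyl]methoxy}benzaldehyde F1.
- Addition of the arylmagnesium bromide 8 (made again from 7) gives racemic (4-bromo-2,6-bis{[2,4-bis(benzyloxy)phenyl]methoxy}phenyl)[3,5-bis(benzyloxy)phenyl]methanol F2.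
- Dess–Martin periodinane in CH2Cl2 gives (4-bromo-2,6-bis{[2,4-bis(benzyloxy)phenyl]methoxy}phenyl)[3,5-bis(benzyloxy)phenyl]methanone F3.
- 1,2-Bis(tert-butyldimethylsilyl)hydrazine with Sc(OTf)3 (1 mol%) gives the N-(tert-butyldimethylsilyl)hydrazone of that ketone F4.
- n-Bu4NF in THF at 0 °C frees the hydrazone 11.

**Further compounds**

F1 | step 3 | 4-bromo-2,6-bis{[2,4-bis(benzyloxy)phenyl]methoxy}benzaldehyde | O=Cc1c(OCc2ccc(OCc3ccccc3)cc2OCc2ccccc2)cc(Br)cc1OCc1ccc(OCc2ccccc2)cc1OCc1ccccc1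
F2 | step 3 | racemic (4-bromo-2,6-bis{[2,4-bis(benzyloxy)phenyl]methoxy}phenyl)[3,5-bis(benzyloxy)phenyl]methanol | OC(c1cc(OCc2ccccc2)cc(OCc2ccccc2)c1)c1c(OCc2ccc(OCc3ccccc3)cc2OCc2ccccc2)cc(Br)cc1OCc1ccc(OCc2ccccc2)cc1OCc1ccccc1
F3 | step 3 | (4-bromo-2,6-bis{[2,4-bis(benzyloxy)phenyl]methoxy}phenyl)[3,5-bis(benzyloxy)phenyl]methanone | O=C(c1cc(OCc2ccccc2)cc(OCc2ccccc2)c1)c1c(OCc2ccc(OCc3ccccc3)cc2OCc2ccccc2)cc(Br)cc1OCc1ccc(OCc2ccccc2)cc1OCc1ccccc1
F4 | step 3 | N-(tert-butyldimethylsilyl)hydrazone of ketone F3 | CC(C)(C)[Si](C)(C)NN=C(c1cc(OCc2ccccc2)cc(OCc2ccccc2)c1)c1c(OCc2ccc(OCc3ccccc3)cc2OCc2ccccc2)cc(Br)cc1OCc1ccc(OCc2ccccc2)cc1OCc1ccccc1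
F5 | step 4 | (2S,3R)-6-bromo-2-[2,4-bis(benzyloxy)phenyl]-3-[3,5-bis(benzyloxy)phenyl]-4-{[2,4-bis(benzyloxy)phenyl]methoxy}-2,3-dihydro-1-benzofuran (antipode of 13) | Brc1cc(OCc2ccc(OCc3ccccc3)cc2OCc2ccccc2)c2c(c1)O[C@H](c1ccc(OCc3ccccc3)cc1OCc1ccccc1)[C@@H]2c1cc(OCc2ccccc2)cc(OCc2ccccc2)c1
F6 | step 5 | (2R,3S)-2-[2,4-bis(benzyloxy)phenyl]-3-[3,5-bis(benzyloxy)phenyl]-6-{(E)-2-[4-(benzyloxy)phenyl]ethenyl}-4-{[2,4-bis(benzyloxy)phenyl]methoxy}-2,3-dihydro-1-benzofuran | c1ccccc1COc1ccc(/C=C/c2cc(OCc3ccc(OCc4ccccc4)cc3OCc3ccccc3)c3c(c2)O[C@@H](c2ccc(OCc4ccccc4)cc2OCc2ccccc2)[C@H]3c2cc(OCc3ccccc3)cc(OCc3ccccc3)c2)cc1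
F7 | step 5 | 4-[(2R,3S)-3-(3,5-dihydroxyphenyl)-4-hydroxy-6-[2-(4-hydroxyphenyl)ethyl]-2,3-dihydro-1-benzofuran-2-yl]benzene-1,3-diol (2-epimer of 19) | Oc1ccc(CCc2cc(O)c3c(c2)O[C@@H](c2ccc(O)cc2O)[C@H]3c2cc(O)cc(O)c2)cc1
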